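We read the flask at 25 h, so we count how many half-lives of the left-handed substrate fit before that time.

| flask | left-handed substrate | right-handed substrate | solid reagent | free catalyst | remark | time |
|---|---|---|---|---|---|---|
| winter | 0.088 M | 0.088 M | 0.0968 M | 4.4 mM | run made earlier |  |
| dawn | 0.088 M | 0.088 M | 0.0968 M | 18 mM | run made earlier |  |
| flask | 0.088 M | 0.088 M | 0.0968 M | 8.8 mM |  | 25 h |

| run | time / h | right-handed substrate / % | left-handed substrate / % | left-handed product / % |
|---|---|---|---|---|
| winter | 2.00 | 49.1 | 39.5 | 8.0 |
| winter | 3.00 | 46.8 | 33.8 | 14.1 |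
| winter | 6.00 | 47.3 | 22.4 | 29.1 |
| winter | 10.0 | 45.8 | 13.9 | 34.6 |
| winter | 15.0 | 45.6 | 9.8 | 41.9 |
| winter | 25.0 | 45.9 | 4.5 | 44.5 |
| dawn | 1.50 | 46.5 | 29.7 | 19.3 |
| dawn | 5.00 | 40.3 | 9.1 | 42.3 |
| dawn | 8.00 | 40.6 | 2.7 | 45.6 |
| dawn | 15.0 | 40.1 | 0.8 | 48.9 |
| dawn | 20.0 | 39.8 | 0 | 49.3 |
| dawn | 25.0 | 41.0 | 1.5 | 48.6 |

(scatter of a reading: 1 percentage point)

- whether the excess of right-handed substrate over left-handed substrate among what is left of the two reaches 90% by 25 h (yes / no)
- the highest excess of right-handed substrate over left-handed substrate among what is left of the two up to 25 h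

- free catalyst is single-handed; left-handed substrate and right-handed substrate are mirror images of each other, charged as a racemate, each of them at the stated concentration
- solid reagent is a solid; its amount is given per volume of the solution
- the numbers in the tables scatter by 1 percentage point (one standard deviation)
- at the start none of the solid reagent is in solution

The right-handed substrate readings drop early and then fall slowly, ending at 45.9% in the winter run and 41.0% in the dawn run. An excess of 90% needs the left-handed substrate at 0.0526 of the right-handed one. Starting from half of the charge, it must therefore halve 4.37 times on the winter ending and 4.53 times on the dawn ending. We call this the halvings needed, n.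

Two extremes bracket the flask. If catalyst buys nothing, the flask repeats the winter run: 3.47 halvings by 25.0 h, fewer than n. If speed follows catalyst in proportion, the flask's 25 h equals 12.2 h of the dawn run, which made 4.21 halvings by 8.00 h and read 0.8% by 15.0 h, under its target.

The early half-lives read 5.18 h and 2.03 h, a speed-up smaller than the rise in catalyst. Treating the decay as pseudo-first-order, speed goes as catalyst to the power 0.663. Keeping winter's late slowing, the flask makes 5.50 halvings, above n. So we say yes, with 1.10% left-handed substrate beside about 43.4% right-handed, a top near 95.0%.

The forecast also says yes, with a top of 96%, above ours, taking the right-handed fall for “a catalyst-linked, limited loss”.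

The flask gives yes: its excess reaches 90% at 21.4 h and tops out at 91.7%.

    free catalyst + left-handed substrate ⇌ catalyst intermediate A (K = 18.0 M⁻¹, k = 12.4 M⁻¹ min⁻¹)
    free catalyst + right-handed substrate ⇌ catalyst intermediate B (K = 23.0 M⁻¹, k = 3.75 M⁻¹ min⁻¹)
    coupling partner + catalyst intermediate A → free catalyst + left-handed product (k = 5.00 M⁻¹ min⁻¹)
    coupling partner + catalyst intermediate B → free catalyst + right-handed product (k = 0.0911 M⁻¹ min⁻¹)
    coupling partner ⇌ dormant form (K = 0.572, k = 0.00603 min⁻¹)
    coupling partner → decomposition product (k = 2.49 × 10⁻⁵ min⁻¹)
    solid reagent ⇌ coupling partner, rate k7*(cs7 - [coupling partner]) while solid is left; crystals form when [coupling partner] > cs7 (solubility = 33.0 mM, k = 0.0321 min⁻¹)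

With 43.3% right-handed substrate standing in the flask at 21.4 h, n comes to 4.46. By 25.0 h the flask's left-handed substrate made 4.74 halvings, 0.210 past our n. At 25.0 h the flask's coupling partner goes to left-handed product 1.8 times as fast as to right-handed product, though the rate constants stand at 54.9 to one. At that time catalyst intermediate B, the resting state, holds 62.2% of the catalyst and catalyst intermediate A holds 2.08%.

(The readings are simulated from invented constants; scatter was added.)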